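The readings stem from a simulated flask on assumed constants.

The vessel is closed, stirred and isothermal, and the flask in it holds 1.0 M of starting material with 2.00 equiv of reagent, to be read at 6.0 min.

| flask | starting material | reagent | remark | time |
|---|---|---|---|---|
| north | 1 M | 1 equiv | run made earlier |  |
| north-east | 1 M | 1.5 equiv | run made earlier |  |
| east | 0.50 M | 2 equiv | run made earlier |  |
| flask | 1.0 M | 2.00 equiv |  | 6.0 min |

| run | time / min | first product / % | triple product / % |
|---|---|---|---|
| north | 1.33 | 35.5 | 1.1 |
| north | 2.50 | 31.6 | 0 |
| north | 4.00 | 33.7 | 1.0 |
| north | 5.00 | 31.7 | 0 |
| north | 6.00 | 31.1 | 2.0 |
| north-east | 0.500 | 40.5 | 0.3 |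
| north-east | 1.50 | 46.6 | 0.5 |
| north-east | 3.00 | 46.8 | 1.4 |
| north-east | 4.00 | 47.4 | 0.9 |
| north-east | 6.00 | 46.7 | 3.1 |
| east | 0.500 | 36.5 | 1.3 |
| east | 0.833 | 45.0 | 0 |
| east | 1.50 | 50.5 | 0 |
| east | 3.00 | 57.3 | 1.4 |
| east | 6.00 | 54.3 | 0.5 |

(readings scatter by 1 percentage point)

- a species is counted by the starting material in it: one side product counts as two
- steps under discussion: starting material + reagent -> first product + by-product; reagent + first product -> double product + by-product; reagent + double product -> triple product + by-product; triple product <-> isomer of the product; starting material + first product -> side product

- equivalents of reagent to starting material, everything else as given, that leave most first product at 6.0 min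
- the amount of first product then, in percent of the starting material charged
- the amount of first product with the amounts as given

The east run looks nearly the same: it has the same equivalents at half the concentration. I take both steps that consume starting material as first order in it, so [starting material] cancels from their ratio, leaving [first product]/[reagent]. At fixed equivalents that ratio does not change with the charge, so the yield at a given conversion is the same in both. Both steps are second order, so the flask reaches that conversion in a time shorter by the ratio of the charges, and I let the highest east reading, 57.3 % at 3.00 min, stand for the flask at 1.50 min.

From there the two flasks part. I take first product to decay pseudo-first-order from that point, with [reagent] as the concentration in its rate. Each unit of starting material takes half a unit of reagent, plus half for each unit ending as first product, so east keeps 0.607 M. East falls to 54.3 % by 6.00 min, which gives a loss constant, first product lost per minute per mole per litre of reagent left, of 0.0295 /M/min, a reading with 1 percentage point of scatter on each reading. The flask keeps 1.21 M, twice as much, and has the time from 1.50 min to 6.0 min to lose first product, so I expect 48.8 %.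

The forecast says “Yield depends on equivalents, not concentration.” It gives 51 % as charged, more than my 48.8 %, and 54.5 % at 3 equiv.

The flask gives 51.6 % as charged, and 55.6 % at 3.18 equiv.

    starting material + reagent → first product + by-product (k = 0.0200 /M/s)
    reagent + first product → double product + by-product (k = 3.30 × 10⁻⁴ /M/s)
    reagent + double product → triple product + by-product (k = 0.0130 /M/s)
    triple product ⇌ isomer of the product (K = 1.60, k = 0.00430 /s)
    starting material + first product → side product (k = 0.0230 /M/s)

Each path taken by itself, the other concentrations as charged, first product has a half-life of 0.50 min against starting material, shorter than 18 min against reagent. The flask holds 41.0 % as side product and 0.121 % of starting material at 3.00 min, and from there first product falls to 51.6 % while side product stays at 41.1 %.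

In the neighbour at 0.40 M, the east reading moves to 3.75 min and the same loss constant gives 55.5 %; computed, it holds 55.7 %, with side product at 40.8 %.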